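**Retrosynthetic overview**
1. Feature: ring A (C4a, C5, C6, C7, C8, C8a, chromene numbering) has oxygen on C5, C7 and C8a and the aroyl group on C6. This is the pattern of a cyclised tetraketide, and its C4a–C8a bond is also the enol-ether bond of the pyran ring (O1, C2, C3, C4).
2. Late bonds: the ring B phenol is unmasked last (MOM ether). The C8–CH2 bond of the prenyl group is cut back to prenyl bromide and the C8–H chromene.
3. Key disconnection C5–C6: ring A is unwound into a 2-pyrone fused to the pyran ring. The lactone carbonyl is the future C5, the pyrone ring oxygen the future O7, and the aroylmethyl CH2 the future C6.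
4. The aroylmethyl arm comes from acylation of the 7-methyl dienolate with MOM-protected methyl 3-hydroxybenzoate. The pyranopyrone comes from 4-hydroxy-6-methyl-2-pyrone and 3-methylbut-2-enal.
5. Ring order: ring B and the pyrone are purchased, the pyran ring is closed in step 1, and ring A is closed in step 4 while the pyrone ring is consumed.

Key step: step 4

Remark: the target has no stereocentre and its C3=C4 double bond is cis by ring constraint, so nothing stereochemical has to be set. Compounds 8 and 9 are drawn as keto tautomers although they should be partly enolised.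

**Step 1**
Reactants: 1 4-hydroxy-6-methyl-2H-pyran-2-one; 2 3-methylbut-2-enal
Product: 4 2,2,7-trimethyl-2H,5H-pyrano[4,3-b]pyran-5-one, via 1-oxatriene 3 (not isolated)
Conditions: piperidinium acetate (20 mol %), Na2SO4, toluene, 80 °C
Reagents that add atoms: none
Why: Knoevenagel condensation of the iminium-activated enal at C3 of the pyrone gives 1-oxatriene 3, which closes onto the C4 ketone oxygen by 6π oxa-electrocyclisation (formal [3+3] annulation); the β,β-disubstituted enal disfavours conjugate addition, the gem-dimethyl terminus favours the closed 2H-pyran, and no stereocentre arises.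

**Step 2**
Reactants: 5 methyl 3-hydroxybenzoate
Product: 6 methyl 3-(methoxymethoxy)benzoate
Conditions: MOMCl, iPr2NEt, CH2Cl2, 0 °C → rt
Reagents that add atoms: chloromethyl methyl ether (MOMCl), COCCl
Why: Williamson-type O-alkylation of the phenol with the reactive α-chloro ether gives the MOM acetal, which should survive the amide base, the methoxide and the DBU used later.

**Step 3**
Reactants: 4 2,2,7-trimethyl-2H,5H-pyrano[4,3-b]pyran-5-one; 6 methyl 3-(methoxymethoxy)benzoate
Product: 8 7-{2-[3-(methoxymethoxy)phenyl]-2-oxoethyl}-2,2-dimethyl-2H,5H-pyrano[4,3-b]pyran-5-one, via lithium dienolate 7 (not isolated)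
Conditions: 4, LiN(iPr)2 (2.1 equiv, commercial solution), THF, −78 °C; then 6, −78 → −20 °C; AcOH quench
Reagents that add atoms: none
Why: vinylogous deprotonation of the 7-methyl group, the only enolisable position of 4, gives the extended dienolate 7, and its crossed Claisen acylation by the non-enolisable ester 6 is driven forward by the second equivalent of base, which stores 8 as its stabilised enolate.

**Step 4**
Reactants: 8 7-{2-[3-(methoxymethoxy)phenyl]-2-oxoethyl}-2,2-dimethyl-2H,5H-pyrano[4,3-b]pyran-5-one
Product: 10 (5,7-dihydroxy-2,2-dimethyl-2H-chromen-6-yl)[3-(methoxymethoxy)phenyl]methanone, via ring-opened keto ester 9 (not isolated)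
Conditions: Mg(OMe)2 (3 equiv, commercial solution in MeOH), MeOH, reflux, N2; cold 1 M HCl work-up
Reagents that add atoms: none
Why: Magnesium-bound methoxide adds to the lactone carbonyl C5 of 8 and the C5–O6 bond breaks, so that O6 leaves as the enolate oxygen on C7 and keto ester 9 forms as the magnesium chelate of its 1,3-diketone, with the third keto group of the tetraketide still masked as the cyclic enol ether C4a=C8a–O1. The chelated diketone carbon, the most acidic position of 9, attacks the ester carbonyl, methoxide is expelled and the acylcyclohexenedione enolises to the arene; this forms the C5–C6 bond, turns O6 into the 7-hydroxyl and makes the step an isomerisation overall. The closest known reaction is the Mg(OMe)2-mediated Claisen (Dieckmann-type) cyclisation of 3,5,7-triketo esters and of their 6-acylmethyl-4-hydroxy-2-pyrone forms to acylphloroglucinols; those substrates react as polyanions, whereas 8 has one acidic site less and its ester stays a neutral β-alkoxyacrylate, which should ease both the opening and the closure. Ring A closes 6-exo-trig (enolate carbon onto the ester C=O), the C4a=C8a double bond inside the pyran ring holds the ester and the diketone arm cis so that no unfavourable folding is needed, and no stereocentre is formed. The selectivity needed is C-acylation against aldol closure, relactonisation, saponification and retro-Claisen cleavage: the aldol donor C4a carries no hydrogen, relactonisation only regenerates 8, water is excluded, the magnesium enolate shields the diketone from methoxide, and aromatisation removes 10 from all equilibria. The regiochemistry is fixed by connectivity, since O1 must end up para to the aroyl group and no isomeric chromene can arise.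

**Step 5**
Reactants: 10 (5,7-dihydroxy-2,2-dimethyl-2H-chromen-6-yl)[3-(methoxymethoxy)phenyl]methanone; 11 1-bromo-3-methylbut-2-ene (prenyl bromide)
Product: 12 [5,7-dihydroxy-2,2-dimethyl-8-(3-methylbut-2-en-1-yl)-2H-chromen-6-yl][3-(methoxymethoxy)phenyl]methanone
Conditions: DBU (1.1 equiv), 11 (1.05 equiv), THF, 0 °C → rt
Reagents that add atoms: none
Why: DBU-mediated C-alkylation of the ambident acylphloroglucinol anion, in which both hydroxyls are hydrogen-bonded to the aroyl carbonyl and C8 (ortho to O7, para to O5) is the only hydrogen-bearing carbon of ring A, so the soft allylic bromide should be taken up there in an SN2 sense with rearomatisation.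

**Step 6**
Reactants: 12 [5,7-dihydroxy-2,2-dimethyl-8-(3-methylbut-2-en-1-yl)-2H-chromen-6-yl][3-(methoxymethoxy)phenyl]methanone
Product: 13 [5,7-dihydroxy-2,2-dimethyl-8-(3-methylbut-2-en-1-yl)-2H-chromen-6-yl](3-hydroxyphenyl)methanone (target)
Conditions: HCl (catalytic, dilute) in MeOH, rt, stopped at full conversion
Reagents that add atoms: none
Why: acid-catalysed acetal exchange with methanol (MOM cleavage) frees the ring B phenol under conditions that should be too mild for addition of the 7-hydroxyl or of methanol to the prenyl or chromene double bonds.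

**Compound list**
1 | 4-hydroxy-6-methyl-2H-pyran-2-one | CC1=CC(O)=CC(=O)O1 | starting material
2 | 3-methylbut-2-enal | CC(C)=CC=O | starting material
3 | (3E)-6-methyl-3-(3-methylbut-2-en-1-ylidene)-2H-pyran-2,4(3H)-dione (1-oxatriene, formed in the flask) | CC(C)=C/C=C1\C(=O)C=C(C)OC1=O | intermediate
4 | 2,2,7-trimethyl-2H,5H-pyrano[4,3-b]pyran-5-one | CC1=CC2=C(C=CC(C)(C)O2)C(=O)O1 | intermediate
5 | methyl 3-hydroxybenzoate | COC(=O)c1cccc(O)c1 | starting material
6 | methyl 3-(methoxymethoxy)benzoate | COCOc1cccc(c1)C(=O)OC | intermediate
7 | lithium 2,2-dimethyl-7-methylidene-2H,7H-pyrano[4,3-b]pyran-5-olate (dienolate of 4, formed in the flask) | [Li+].C=C1C=C2OC(C)(C)C=CC2=C([O-])O1 | intermediate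
8 | 7-{2-[3-(methoxymethoxy)phenyl]-2-oxoethyl}-2,2-dimethyl-2H,5H-pyrano[4,3-b]pyran-5-one | COCOc1cccc(c1)C(=O)CC1=CC2=C(C=CC(C)(C)O2)C(=O)O1 | intermediate
9 | methyl 6-{4-[3-(methoxymethoxy)phenyl]-2,4-dioxobutyl}-2,2-dimethyl-2H-pyran-5-carboxylate (present as its magnesium chelate, formed in the flask) | COCOc1cccc(c1)C(=O)CC(=O)CC1=C(C(=O)OC)C=CC(C)(C)O1 | intermediate
10 | (5,7-dihydroxy-2,2-dimethyl-2H-chromen-6-yl)[3-(methoxymethoxy)phenyl]methanone | COCOc1cccc(c1)C(=O)c1c(O)cc2OC(C)(C)C=Cc2c1O | intermediate
11 | 1-bromo-3-methylbut-2-ene (prenyl bromide) | CC(C)=CCBr | starting material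
12 | [5,7-dihydroxy-2,2-dimethyl-8-(3-methylbut-2-en-1-yl)-2H-chromen-6-yl][3-(methoxymethoxy)phenyl]methanone | COCOc1cccc(c1)C(=O)c1c(O)c(CC=C(C)C)c2OC(C)(C)C=Cc2c1O | intermediate
13 | [5,7-dihydroxy-2,2-dimethyl-8-(3-methylbut-2-en-1-yl)-2H-chromen-6-yl](3-hydroxyphenyl)methanone | CC(C)=CCc1c(O)c(C(=O)c2cccc(O)c2)c(O)c2c1OC(C)(C)C=C2 | target

**Total step count:** 6. **Longest linear sequence:** 5 (steps 1, 3, 4, 5, 6, or equally steps 2, 3, 4, 5, 6).

**Steps most likely to fail**

**Step 4 (ring transformation).** Three things may go wrong.
- Lactone opening may stay a fast, unproductive equilibrium, with relactonisation outrunning C-acylation.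
- The diketone may be cleaved by methoxide in a retro-Claisen sense.
- The monocyclic 2H-pyran stage may open electrocyclically and be intercepted by methoxide.

The fallback sets out from 1 and 6 and returns at 10. It inverts the order of ring formation, so that the ring transformation runs on its parent substrate class. The dianion of 1 (LiN(iPr)2, 3 equiv, THF, −78 → 0 °C) is acylated at the methyl group with 6 to give 4-hydroxy-6-{2-[3-(methoxymethoxy)phenyl]-2-oxoethyl}-2H-pyran-2-one F1. Mg(OMe)2 in refluxing MeOH converts this into [3-(methoxymethoxy)phenyl](2,4,6-trihydroxyphenyl)methanone F2. F2 is then condensed with 2 (ethylenediammonium diacetate cat., toluene, reflux) by Knoevenagel condensation and oxa-6π closure to 10. The price is loss of the built-in regiocontrol: the closure can engage the hydroxyl para or ortho to the aroyl group, so a chromatographic separation becomes necessary.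

**Step 5 (C-prenylation).** Three things may go wrong.
- O-alkylation of the chelated hydroxyls may compete.
- A second alkylation at C8 may occur with dearomatisation.
- Conversion may be incomplete, because ring A holds only two free hydroxyls.

The fallback sets out from 10 and returns at 12. It brings in the carbon chain by sigmatropic transfer instead of intermolecular C-alkylation. Allyl bromide and K2CO3 in acetone give [5-hydroxy-2,2-dimethyl-7-(prop-2-en-1-yloxy)-2H-chromen-6-yl][3-(methoxymethoxy)phenyl]methanone F3. Claisen rearrangement (Eu(fod)3 cat., toluene, 100 °C) moves the allyl group to the only free ortho carbon and gives [5,7-dihydroxy-2,2-dimethyl-8-(prop-2-en-1-yl)-2H-chromen-6-yl][3-(methoxymethoxy)phenyl]methanone F4. Cross metathesis with excess 2-methylbut-2-ene (second-generation Grubbs catalyst, CH2Cl2, 40 °C) then gives 12; the hindered chromene double bond next to the quaternary C2 should stay a spectator. Allylation on the other chelated hydroxyl would do no harm. Both of its ortho positions are blocked, so a Claisen–Cope sequence should carry the allyl group to the same carbon, C8.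

**Step 3 (acylation of the dienolate).** Three things may go wrong.
- The stabilised dienolate may attack the methyl ester only slowly.
- On warming it may condense with the lactone of unreacted pyranopyrone.
- The surplus amide may metalate the ester between its two directing groups.

The fallback sets out from 4 and returns at 8. It replaces the acylation by an addition followed by an oxidation. Commercial 3-hydroxybenzaldehyde is protected (MOMCl, iPr2NEt, CH2Cl2) as 3-(methoxymethoxy)benzaldehyde F5. Dienolate 7 (from 4 with LiN(iPr)2, 1.05 equiv, THF, −78 °C) adds to F5 in a vinylogous aldol addition. This gives racemic 7-{2-hydroxy-2-[3-(methoxymethoxy)phenyl]ethyl}-2,2-dimethyl-2H,5H-pyrano[4,3-b]pyran-5-one F6. Dess–Martin periodinane in NaHCO3-buffered CH2Cl2 oxidises the benzylic alcohol to 8, which removes the transient stereocentre.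

**Further compounds**
F1 | step 4 | 4-hydroxy-6-{2-[3-(methoxymethoxy)phenyl]-2-oxoethyl}-2H-pyran-2-one | COCOc1cccc(c1)C(=O)CC1=CC(O)=CC(=O)O1
F2 | step 4 | [3-(methoxymethoxy)phenyl](2,4,6-trihydroxyphenyl)methanone | COCOc1cccc(c1)C(=O)c1c(O)cc(O)cc1O
F3 | step 5 | [5-hydroxy-2,2-dimethyl-7-(prop-2-en-1-yloxy)-2H-chromen-6-yl][3-(methoxymethoxy)phenyl]methanone | COCOc1cccc(c1)C(=O)c1c(OCC=C)cc2OC(C)(C)C=Cc2c1O
F4 | step 5 | [5,7-dihydroxy-2,2-dimethyl-8-(prop-2-en-1-yl)-2H-chromen-6-yl][3-(methoxymethoxy)phenyl]methanone | COCOc1cccc(c1)C(=O)c1c(O)c(CC=C)c2OC(C)(C)C=Cc2c1O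
F5 | step 3 | 3-(methoxymethoxy)benzaldehyde | COCOc1cccc(C=O)c1
F6 | step 3 | 7-{2-hydroxy-2-[3-(methoxymethoxy)phenyl]ethyl}-2,2-dimethyl-2H,5H-pyrano[4,3-b]pyran-5-one (racemic) | COCOc1cccc(c1)C(O)CC1=CC2=C(C=CC(C)(C)O2)C(=O)O1
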